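**Retrosynthetic overview**
1. Target 29 ⇐ tricyclic alcohol 23 by angeloylation, C11 oxidation with alkene conjugation (verbenone-type enone), and C5 acetylation.
2. Seven-membered ring (formed last): C6–C7 bond by intramolecular ester-enolate aldol onto the bridging cyclobutanone of 18, then radical C7–O → C7–H.
3. Cyclobutane and six-membered ring (formed together, first): crossed intramolecular vinylketene–alkene [2+2] of acyclic acid 15; the C11 silyloxy stereocentre relays absolute configuration to C1, C2 and C8 and later becomes the ketone.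
4. Acid 15 ⇐ enal 8 + senecioate dienolate 12 (catalytic asymmetric vinylogous Mukaiyama aldol, sets C11); 8 ⇐ geranyl acetate + Evans propionate aldol (sets C5).
5. This avoids the enone–alkene photocycloaddition and the verbenone chiral-pool approaches.

Convention: locants C1–C11 and C15 in the text are those of the target core, tricyclo[5.4.0.0(2,8)]undecane (C1–C7 and C2–C8 bonds; C6 bears CH3 and the CH2O carbon C15; C11 is the ketone carbon); metal alkoxides that are only protonated on aqueous work-up are not numbered.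

**Step 1**
Reactants: 1 geranyl acetate [(2E)-3,7-dimethylocta-2,6-dien-1-yl acetate]
Product: 2 (2E)-3-methyl-6-oxohex-2-en-1-yl acetate
Conditions: O3 (1.0 equiv), CH2Cl2, pyridine, −78 °C; then Me2S, −78 °C → rt
Reagents that add atoms: ozone, [O-][O+]=O
Why: Chemoselective ozonolysis cleaves the electron-rich remote trisubstituted alkene while the alkene deactivated by the allylic acetate (future C1=C2, E) survives untouched.

**Step 2**
Reactants: 3 (4S)-4-benzyl-3-propanoyl-1,3-oxazolidin-2-one; 2 (2E)-3-methyl-6-oxohex-2-en-1-yl acetate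
Product: 5 (4S)-4-benzyl-3-[(2S,3R,6E)-8-acetoxy-3-hydroxy-2,6-dimethyloct-6-enoyl]-1,3-oxazolidin-2-one, via Z dibutylboron enolate 4 (not isolated)
Conditions: Bu2BOTf, i-Pr2NEt, CH2Cl2, 0 °C; then 2, −78 → 0 °C; then pH 7 buffer, MeOH, 30% H2O2, 0 °C
Reagents that add atoms: none
Why: Evans syn aldol, in which the Z boron enolate reacts through a Zimmerman–Traxler chair on the face opposite the benzyl group and gives the 2S,3R adduct, so the R carbinol that becomes C5 is set by the auxiliary.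

**Step 3**
Reactants: 5 (4S)-4-benzyl-3-[(2S,3R,6E)-8-acetoxy-3-hydroxy-2,6-dimethyloct-6-enoyl]-1,3-oxazolidin-2-one
Product: 6 methyl (2S,3R,6E)-3,8-dihydroxy-2,6-dimethyloct-6-enoate
Conditions: NaOMe (0.3 equiv), MeOH, 0 °C
Reagents that add atoms: methanol, CO
Why: Methoxide-catalysed transesterification removes the auxiliary as the methyl ester and cleaves the allylic acetate in the same operation without touching the carbinol stereocentre.

**Step 4**
Reactants: 6 methyl (2S,3R,6E)-3,8-dihydroxy-2,6-dimethyloct-6-enoate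
Product: 7 methyl (2S,3R,6E)-3-hydroxy-2,6-dimethyl-8-oxooct-6-enoate
Conditions: MnO2, CH2Cl2, rt
Reagents that add atoms: none
Why: Allylic oxidation with MnO2 converts only the primary allylic alcohol into the E enal and leaves the secondary alcohol alone.

**Step 5**
Reactants: 7 methyl (2S,3R,6E)-3-hydroxy-2,6-dimethyl-8-oxooct-6-enoate
Product: 8 methyl (2S,3R,6E)-3-[(tert-butyldimethylsilyl)oxy]-2,6-dimethyl-8-oxooct-6-enoate
Conditions: TBSCl, imidazole, DMF, rt
Reagents that add atoms: tert-butyl(chloro)dimethylsilane, CC(C)(C)[Si](C)(C)Cl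
Why: Standard O-silylation installs the bulky, weakly coordinating ether that is needed in step 11 to enforce a non-chelated aldol transition state.

**Step 6**
Reactants: 9 3-methylbut-2-enoic acid
Product: 10 tert-butyl 3-methylbut-2-enoate
Conditions: t-BuOC(=NH)CCl3, BF3·OEt2 (cat.), CH2Cl2/cyclohexane, rt
Reagents that add atoms: tert-butyl 2,2,2-trichloroacetimidate, CC(C)(C)OC(=N)C(Cl)(Cl)Cl
Why: Acid-catalysed imidate tert-butylation gives an ester that can later be cleaved in the presence of the methyl ester.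

**Step 7**
Reactants: 10 tert-butyl 3-methylbut-2-enoate
Product: 12 tert-butyl[(1-tert-butoxy-3-methylbuta-1,3-dien-1-yl)oxy]dimethylsilane, via lithium dienolate 11 (not isolated)
Conditions: LiN(i-Pr)2, THF/DMPU, −78 °C; then TBSCl, −78 °C → rt
Reagents that add atoms: tert-butyl(chloro)dimethylsilane, CC(C)(C)[Si](C)(C)Cl
Why: Kinetic gamma-deprotonation of the senecioate and O-silylation give the silyl dienol ether (silyl ketene acetal) for the vinylogous aldol; its ketene-acetal geometry is inconsequential.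

**Step 8**
Reactants: 8 methyl (2S,3R,6E)-3-[(tert-butyldimethylsilyl)oxy]-2,6-dimethyl-8-oxooct-6-enoate; 12 tert-butyl[(1-tert-butoxy-3-methylbuta-1,3-dien-1-yl)oxy]dimethylsilane
Product: 13 1-tert-butyl 12-methyl (2E,5R,6E,10R,11S)-10-[(tert-butyldimethylsilyl)oxy]-5-hydroxy-3,7,11-trimethyldodeca-2,6-dienedioate
Conditions: SiCl4 (1.1 equiv), (R,R)-bisphosphoramide N,N'-bis[(11bR)-3,5-dimethyl-4-oxido-3,5-dihydro-4H-dinaphtho[2,1-d:1',2'-f][1,3,2]diazaphosphepin-4-yl]-N,N'-dimethylpentane-1,5-diamine (5 mol %), i-Pr2NEt (10 mol %), CH2Cl2, −78 °C; then aq. KF/NaHCO3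
Reagents that add atoms: none
Why: Lewis-base-activated SiCl4 vinylogous Mukaiyama aldol, in which the chiral phosphoramide-bound silicon cation directs gamma-attack of the dienolate on the Re face of the enal, sets the R carbinol (C11) and the E enoate under catalyst control.

**Step 9**
Reactants: 13 1-tert-butyl 12-methyl (2E,5R,6E,10R,11S)-10-[(tert-butyldimethylsilyl)oxy]-5-hydroxy-3,7,11-trimethyldodeca-2,6-dienedioate
Product: 15 (2E,5R,6E,10R,11S)-10-[(tert-butyldimethylsilyl)oxy]-12-methoxy-3,7,11-trimethyl-12-oxo-5-[(triethylsilyl)oxy]dodeca-2,6-dienoic acid, via bis(triethylsilyl) ester-ether 14 (not isolated)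
Conditions: TESOTf (3 equiv), 2,6-lutidine, CH2Cl2, 0 °C → rt; then pH 7 buffer, THF
Reagents that add atoms: triethylsilyl trifluoromethanesulfonate, CC[Si](CC)(CC)OS(=O)(=O)C(F)(F)F
Why: Silyl-triflate-mediated tert-butyl ester cleavage (loss of isobutene) and O-silylation of the C11 alcohol occur together, and the silyl ester hydrolyses on work-up while the methyl ester and both silyl ethers survive.

**Step 10**
Reactants: 15 (2E,5R,6E,10R,11S)-10-[(tert-butyldimethylsilyl)oxy]-12-methoxy-3,7,11-trimethyl-12-oxo-5-[(triethylsilyl)oxy]dodeca-2,6-dienoic acid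
Product: 18 methyl (2S,3R)-3-[(tert-butyldimethylsilyl)oxy]-2-methyl-5-{(1S,4R,5S,7S)-7-methyl-2-methylidene-6-oxo-4-[(triethylsilyl)oxy]bicyclo[3.1.1]heptan-7-yl}pentanoate, via acid chloride 16 (not isolated), via vinylketene 17 (not isolated)
Conditions: Me2C=C(Cl)NMe2, CH2Cl2, rt; then slow addition (8 h) to Et3N, toluene, 110 °C (0.005 M)
Reagents that add atoms: none
Why: In this intramolecular vinylketene–alkene [2+2] cycloaddition (crossed mode) the ketene carbonyl carbon C7 bonds to C1 and the alpha carbon C8 to the cation-stabilising disubstituted C2, the E alkene places the C2 methyl over the three-carbon bridge, and A(1,3) strain keeps C11–H in the alkene plane so that the ketene adds anti to the OSiEt3 group, which fixes C1, C2 and C8 from the single C11 stereocentre.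

**Step 11**
Reactants: 18 methyl (2S,3R)-3-[(tert-butyldimethylsilyl)oxy]-2-methyl-5-{(1S,4R,5S,7S)-7-methyl-2-methylidene-6-oxo-4-[(triethylsilyl)oxy]bicyclo[3.1.1]heptan-7-yl}pentanoate
Product: 21 methyl (1S,2S,5R,6S,7S,8S,11R)-5-[(tert-butyldimethylsilyl)oxy]-7-[(methoxyoxalyl)oxy]-2,6-dimethyl-9-methylidene-11-[(triethylsilyl)oxy]tricyclo[5.4.0.0(2,8)]undecane-6-carboxylate, via lithium ester enolate 19 (not isolated), via lithium aldolate 20 (not isolated)
Conditions: LiN(i-Pr)2 (1.15 equiv), THF, −78 °C; then ClC(O)CO2Me, −78 → 0 °C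
Reagents that add atoms: methyl chlorooxoacetate, COC(=O)C(=O)Cl
Why: In this intramolecular ester-enolate aldol addition to the strained, non-enolisable cyclobutanone the tether from C2 forces attack on the lower face of C7, the non-chelated A(1,3)-minimised enolate conformer (C5–H eclipsing the enolate, OSi anti to the forming bond) sets C6 with CH3 cis and CO2Me trans to the C5 oxygen, and O-acylation of the aldolate to the methyl oxalate blocks retro-aldol.

**Step 12**
Reactants: 21 methyl (1S,2S,5R,6S,7S,8S,11R)-5-[(tert-butyldimethylsilyl)oxy]-7-[(methoxyoxalyl)oxy]-2,6-dimethyl-9-methylidene-11-[(triethylsilyl)oxy]tricyclo[5.4.0.0(2,8)]undecane-6-carboxylate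
Product: 22 methyl (1S,2S,5R,6R,7R,8S,11R)-5-[(tert-butyldimethylsilyl)oxy]-2,6-dimethyl-9-methylidene-11-[(triethylsilyl)oxy]tricyclo[5.4.0.0(2,8)]undecane-6-carboxylate
Conditions: Bu3SnH (4 equiv), AIBN, toluene, 110 °C
Reagents that add atoms: none
Why: Barton–McCombie-type radical deoxygenation of the tertiary methyl oxalate gives a C7 cyclobutyl radical that can only take hydrogen on the face opposite the seven-membered ring, which delivers the required C7–H.

**Step 13**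
Reactants: 22 methyl (1S,2S,5R,6R,7R,8S,11R)-5-[(tert-butyldimethylsilyl)oxy]-2,6-dimethyl-9-methylidene-11-[(triethylsilyl)oxy]tricyclo[5.4.0.0(2,8)]undecane-6-carboxylate
Product: 23 [(1S,2S,5R,6S,7R,8S,11R)-5-[(tert-butyldimethylsilyl)oxy]-2,6-dimethyl-9-methylidene-11-[(triethylsilyl)oxy]tricyclo[5.4.0.0(2,8)]undecan-6-yl]methanol
Conditions: LiAlH4, THF, 0 °C → rt
Reagents that add atoms: none
Why: Hydride reduction of the hindered ester gives the neopentyl primary alcohol (C15) while silyl ethers and the isolated alkene are inert.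

**Step 14**
Reactants: 23 [(1S,2S,5R,6S,7R,8S,11R)-5-[(tert-butyldimethylsilyl)oxy]-2,6-dimethyl-9-methylidene-11-[(triethylsilyl)oxy]tricyclo[5.4.0.0(2,8)]undecan-6-yl]methanol
Product: 24 [(1S,2S,5R,6S,7R,8S,11R)-5-[(tert-butyldimethylsilyl)oxy]-2,6-dimethyl-9-methylidene-11-[(triethylsilyl)oxy]tricyclo[5.4.0.0(2,8)]undecan-6-yl]methyl (2Z)-2-methylbut-2-enoate
Conditions: angelic anhydride (1.5 equiv), Cs2CO3, MeCN, rt
Reagents that add atoms: angelic anhydride, C/C=C(/C)C(=O)OC(=O)/C(C)=C\C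
Why: Base-mediated O-acylation with the preformed anhydride avoids nucleophilic catalysts and acyl-pyridinium intermediates, so the Z (angelate) geometry is retained.

**Step 15**
Reactants: 24 [(1S,2S,5R,6S,7R,8S,11R)-5-[(tert-butyldimethylsilyl)oxy]-2,6-dimethyl-9-methylidene-11-[(triethylsilyl)oxy]tricyclo[5.4.0.0(2,8)]undecan-6-yl]methyl (2Z)-2-methylbut-2-enoate
Product: 25 [(1S,2S,5R,6S,7R,8S,11R)-5-[(tert-butyldimethylsilyl)oxy]-11-hydroxy-2,6-dimethyl-9-methylidenetricyclo[5.4.0.0(2,8)]undecan-6-yl]methyl (2Z)-2-methylbut-2-enoate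
Conditions: PPTS (cat.), MeOH/CH2Cl2, 0 °C
Reagents that add atoms: none
Why: Mild acid-catalysed methanolysis removes the less hindered triethylsilyl ether selectively and leaves the neopentyl tert-butyldimethylsilyl ether and the angelate.

**Step 16**
Reactants: 25 [(1S,2S,5R,6S,7R,8S,11R)-5-[(tert-butyldimethylsilyl)oxy]-11-hydroxy-2,6-dimethyl-9-methylidenetricyclo[5.4.0.0(2,8)]undecan-6-yl]methyl (2Z)-2-methylbut-2-enoate
Product: 27 [(1S,2S,5R,6S,7R,8S)-5-[(tert-butyldimethylsilyl)oxy]-2,6,9-trimethyl-11-oxotricyclo[5.4.0.0(2,8)]undec-9-en-6-yl]methyl (2Z)-2-methylbut-2-enoate, via beta-gamma-unsaturated ketone 26 (not isolated)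
Conditions: Dess–Martin periodinane, NaHCO3, CH2Cl2, rt; then DBU (0.2 equiv), 0 °C, 15 min
Reagents that add atoms: none
Why: Dess–Martin oxidation gives the beta,gamma-unsaturated ketone and base-mediated conjugation through the dienolate moves the exocyclic alkene into the ring to give the verbenone-type enone, which also erases the relay stereocentre C11.

**Step 17**
Reactants: 27 [(1S,2S,5R,6S,7R,8S)-5-[(tert-butyldimethylsilyl)oxy]-2,6,9-trimethyl-11-oxotricyclo[5.4.0.0(2,8)]undec-9-en-6-yl]methyl (2Z)-2-methylbut-2-enoate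
Product: 28 [(1S,2S,5R,6S,7R,8S)-5-hydroxy-2,6,9-trimethyl-11-oxotricyclo[5.4.0.0(2,8)]undec-9-en-6-yl]methyl (2Z)-2-methylbut-2-enoate
Conditions: HF·pyridine, THF, 0 °C → rt
Reagents that add atoms: none
Why: Fluoride-mediated desilylation under acidic, non-basic conditions frees the hindered C5 alcohol without 1,3-acyl migration of the angelate.

**Step 18**
Reactants: 28 [(1S,2S,5R,6S,7R,8S)-5-hydroxy-2,6,9-trimethyl-11-oxotricyclo[5.4.0.0(2,8)]undec-9-en-6-yl]methyl (2Z)-2-methylbut-2-enoate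
Product: 29 [(1S,2S,5R,6S,7R,8S)-5-acetoxy-2,6,9-trimethyl-11-oxotricyclo[5.4.0.0(2,8)]undec-9-en-6-yl]methyl (2Z)-2-methylbut-2-enoate (CNP0374220.2)
Conditions: Ac2O, pyridine, DMAP (cat.), rt
Reagents that add atoms: acetic anhydride, CC(=O)OC(C)=O
Why: DMAP-catalysed acetylation of the secondary alcohol completes the target, whose six stereocentres (C1, C2, C5, C6, C7, C8) were all set in steps 2, 10, 11 and 12.

**Compound list**
1 | geranyl acetate, (2E)-3,7-dimethylocta-2,6-dien-1-yl acetate | CC(=O)OC/C=C(\C)CCC=C(C)C | starting material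
2 | (2E)-3-methyl-6-oxohex-2-en-1-yl acetate | CC(=O)OC/C=C(\C)CCC=O | intermediate
3 | (4S)-4-benzyl-3-propanoyl-1,3-oxazolidin-2-one | CCC(=O)N1[C@@H](Cc2ccccc2)COC1=O | starting material
4 | Z dibutylboron enolate of 3 | C/C=C(\OB(CCCC)CCCC)N1[C@@H](Cc2ccccc2)COC1=O | intermediate
5 | (4S)-4-benzyl-3-[(2S,3R,6E)-8-acetoxy-3-hydroxy-2,6-dimethyloct-6-enoyl]-1,3-oxazolidin-2-one | CC(=O)OC/C=C(\C)CC[C@@H](O)[C@H](C)C(=O)N1[C@@H](Cc2ccccc2)COC1=O | intermediate
6 | methyl (2S,3R,6E)-3,8-dihydroxy-2,6-dimethyloct-6-enoate | OC/C=C(\C)CC[C@@H](O)[C@H](C)C(=O)OC | intermediate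
7 | methyl (2S,3R,6E)-3-hydroxy-2,6-dimethyl-8-oxooct-6-enoate | O=C/C=C(\C)CC[C@@H](O)[C@H](C)C(=O)OC | intermediate
8 | methyl (2S,3R,6E)-3-[(tert-butyldimethylsilyl)oxy]-2,6-dimethyl-8-oxooct-6-enoate | O=C/C=C(\C)CC[C@@H](O[Si](C)(C)C(C)(C)C)[C@H](C)C(=O)OC | intermediate
9 | 3-methylbut-2-enoic acid | CC(C)=CC(=O)O | starting material
10 | tert-butyl 3-methylbut-2-enoate | CC(C)=CC(=O)OC(C)(C)C | intermediate
11 | lithium dienolate of 10 (ketene-acetal geometry not defined) | C=C(C)C=C(O[Li])OC(C)(C)C | intermediate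
12 | tert-butyl[(1-tert-butoxy-3-methylbuta-1,3-dien-1-yl)oxy]dimethylsilane (geometry as obtained) | C=C(C)C=C(OC(C)(C)C)O[Si](C)(C)C(C)(C)C | intermediate
13 | 1-tert-butyl 12-methyl (2E,5R,6E,10R,11S)-10-[(tert-butyldimethylsilyl)oxy]-5-hydroxy-3,7,11-trimethyldodeca-2,6-dienedioate | CC(C)(C)OC(=O)/C=C(\C)C[C@@H](O)/C=C(\C)CC[C@@H](O[Si](C)(C)C(C)(C)C)[C@H](C)C(=O)OC | intermediate
14 | triethylsilyl ester of 15 (5-O-triethylsilyl ether) | CC[Si](CC)(CC)OC(=O)/C=C(\C)C[C@@H](O[Si](CC)(CC)CC)/C=C(\C)CC[C@@H](O[Si](C)(C)C(C)(C)C)[C@H](C)C(=O)OC | intermediate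
15 | (2E,5R,6E,10R,11S)-10-[(tert-butyldimethylsilyl)oxy]-12-methoxy-3,7,11-trimethyl-12-oxo-5-[(triethylsilyl)oxy]dodeca-2,6-dienoic acid | OC(=O)/C=C(\C)C[C@@H](O[Si](CC)(CC)CC)/C=C(\C)CC[C@@H](O[Si](C)(C)C(C)(C)C)[C@H](C)C(=O)OC | intermediate
16 | acid chloride of 15 | ClC(=O)/C=C(\C)C[C@@H](O[Si](CC)(CC)CC)/C=C(\C)CC[C@@H](O[Si](C)(C)C(C)(C)C)[C@H](C)C(=O)OC | intermediate
17 | vinylketene from 16 (3-methylidene, 5R-silyloxy, 6E) | O=C=CC(=C)C[C@@H](O[Si](CC)(CC)CC)/C=C(\C)CC[C@@H](O[Si](C)(C)C(C)(C)C)[C@H](C)C(=O)OC | intermediate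
18 | methyl (2S,3R)-3-[(tert-butyldimethylsilyl)oxy]-2-methyl-5-{(1S,4R,5S,7S)-7-methyl-2-methylidene-6-oxo-4-[(triethylsilyl)oxy]bicyclo[3.1.1]heptan-7-yl}pentanoate (OSiEt3 on the side of the carbonyl bridge; 7-methyl over the three-carbon bridge) | O=C1[C@H]2C(=C)C[C@@H](O[Si](CC)(CC)CC)[C@@H]1[C@@]2(C)CC[C@@H](O[Si](C)(C)C(C)(C)C)[C@H](C)C(=O)OC | intermediate
19 | lithium ester enolate of 18 (enolate geometry not defined) | O=C1[C@H]2C(=C)C[C@@H](O[Si](CC)(CC)CC)[C@@H]1[C@@]2(C)CC[C@@H](O[Si](C)(C)C(C)(C)C)C(C)=C(OC)O[Li] | intermediate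
20 | lithium C7 alkoxide (aldolate) of the tricyclic ester | COC(=O)[C@]1(C)[C@]2(O[Li])[C@H]3C(=C)C[C@@H](O[Si](CC)(CC)CC)[C@@H]2[C@@]3(C)CC[C@H]1O[Si](C)(C)C(C)(C)C | intermediate
21 | methyl (1S,2S,5R,6S,7S,8S,11R)-5-[(tert-butyldimethylsilyl)oxy]-7-[(methoxyoxalyl)oxy]-2,6-dimethyl-9-methylidene-11-[(triethylsilyl)oxy]tricyclo[5.4.0.0(2,8)]undecane-6-carboxylate | COC(=O)[C@]1(C)[C@]2(OC(=O)C(=O)OC)[C@H]3C(=C)C[C@@H](O[Si](CC)(CC)CC)[C@@H]2[C@@]3(C)CC[C@H]1O[Si](C)(C)C(C)(C)C | intermediate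
22 | methyl (1S,2S,5R,6R,7R,8S,11R)-5-[(tert-butyldimethylsilyl)oxy]-2,6-dimethyl-9-methylidene-11-[(triethylsilyl)oxy]tricyclo[5.4.0.0(2,8)]undecane-6-carboxylate | COC(=O)[C@]1(C)[C@@H]2[C@H]3C(=C)C[C@@H](O[Si](CC)(CC)CC)[C@@H]2[C@@]3(C)CC[C@H]1O[Si](C)(C)C(C)(C)C | intermediate
23 | [(1S,2S,5R,6S,7R,8S,11R)-5-[(tert-butyldimethylsilyl)oxy]-2,6-dimethyl-9-methylidene-11-[(triethylsilyl)oxy]tricyclo[5.4.0.0(2,8)]undecan-6-yl]methanol | OC[C@]1(C)[C@@H]2[C@H]3C(=C)C[C@@H](O[Si](CC)(CC)CC)[C@@H]2[C@@]3(C)CC[C@H]1O[Si](C)(C)C(C)(C)C | intermediate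
24 | [(1S,2S,5R,6S,7R,8S,11R)-5-[(tert-butyldimethylsilyl)oxy]-2,6-dimethyl-9-methylidene-11-[(triethylsilyl)oxy]tricyclo[5.4.0.0(2,8)]undecan-6-yl]methyl (2Z)-2-methylbut-2-enoate | C/C=C(/C)C(=O)OC[C@]1(C)[C@@H]2[C@H]3C(=C)C[C@@H](O[Si](CC)(CC)CC)[C@@H]2[C@@]3(C)CC[C@H]1O[Si](C)(C)C(C)(C)C | intermediate
25 | [(1S,2S,5R,6S,7R,8S,11R)-5-[(tert-butyldimethylsilyl)oxy]-11-hydroxy-2,6-dimethyl-9-methylidenetricyclo[5.4.0.0(2,8)]undecan-6-yl]methyl (2Z)-2-methylbut-2-enoate | C/C=C(/C)C(=O)OC[C@]1(C)[C@@H]2[C@H]3C(=C)C[C@@H](O)[C@@H]2[C@@]3(C)CC[C@H]1O[Si](C)(C)C(C)(C)C | intermediate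
26 | [(1S,2S,5R,6S,7R,8S)-5-[(tert-butyldimethylsilyl)oxy]-2,6-dimethyl-9-methylidene-11-oxotricyclo[5.4.0.0(2,8)]undecan-6-yl]methyl (2Z)-2-methylbut-2-enoate | C/C=C(/C)C(=O)OC[C@]1(C)[C@@H]2[C@H]3C(=C)CC(=O)[C@@H]2[C@@]3(C)CC[C@H]1O[Si](C)(C)C(C)(C)C | intermediate
27 | [(1S,2S,5R,6S,7R,8S)-5-[(tert-butyldimethylsilyl)oxy]-2,6,9-trimethyl-11-oxotricyclo[5.4.0.0(2,8)]undec-9-en-6-yl]methyl (2Z)-2-methylbut-2-enoate | C/C=C(/C)C(=O)OC[C@]1(C)[C@@H]2[C@H]3C(C)=CC(=O)[C@@H]2[C@@]3(C)CC[C@H]1O[Si](C)(C)C(C)(C)C | intermediate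
28 | [(1S,2S,5R,6S,7R,8S)-5-hydroxy-2,6,9-trimethyl-11-oxotricyclo[5.4.0.0(2,8)]undec-9-en-6-yl]methyl (2Z)-2-methylbut-2-enoate | C/C=C(/C)C(=O)OC[C@]1(C)[C@@H]2[C@H]3C(C)=CC(=O)[C@@H]2[C@@]3(C)CC[C@H]1O | intermediate
29 | [(1S,2S,5R,6S,7R,8S)-5-acetoxy-2,6,9-trimethyl-11-oxotricyclo[5.4.0.0(2,8)]undec-9-en-6-yl]methyl (2Z)-2-methylbut-2-enoate | C/C=C(/C)C(=O)OC[C@]1(C)[C@@H]2[C@H]3C(C)=CC(=O)[C@@H]2[C@@]3(C)CC[C@H]1OC(C)=O | target

**Step count and risk**
Total step count: 18. Longest linear sequence: 16 (steps 1–5 and 8–18; steps 6–7 make dienolate 12).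

Steps most likely to fail:

Step 10 (vinylketene [2+2]). The allylic silyloxy group lowers the alkene's nucleophilicity, so ketene dimerisation or the isomeric dienylketene may compete, and the facial selectivity rests on the A(1,3) argument alone. Fallback: setting out from acid 15, amide coupling with pyrrolidine (EDC·HCl, HOBt) gives the pyrrolidine amide F1. Tf2O and 2,4,6-collidine in 1,2-dichloroethane (0 → 80 °C) then generate the more electrophilic, non-dimerising vinylketeniminium ion, whose intramolecular [2+2] gives the cyclobutaniminium triflate F2. Aqueous NaHCO3 hydrolysis of F2 returns to the route at ketone 18.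

Step 11 (aldol ring closure and oxalate trapping). The free lithium enolate can lose the beta-silyloxy group, the C6 selectivity depends on a non-chelated transition state, and the hindered aldolate may acylate slowly. Fallback: setting out from 18, LiN(i-Pr)2 with Me3SiCl present at −78 °C gives the trimethylsilyl ketene acetal F3. BF3·OEt2 in CH2Cl2 at −78 °C closes the ring by a Mukaiyama aldol through an open transition state with the same A(1,3) control, giving the tertiary alcohol F4. ClC(O)CO2Me, pyridine and DMAP convert F4 into oxalate 21, where the route is rejoined.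

Step 12 (radical deoxygenation). The hindered tertiary oxalate may fragment slowly, and the C7 cyclobutyl radical could ring-open before hydrogen transfer. Fallback: setting out from 21, CsOH (1 equiv, THF/H2O, 0 °C) hydrolyses only the oxalate methyl ester to the caesium oxalate F5. Visible-light photoredox decarboxylation of F5 with [Ir(dF(CF3)ppy)2(dtbbpy)]PF6 (1 mol %) and 2,4,6-triisopropylthiophenol as hydrogen-atom donor (DME/DMF, blue LEDs, rt) generates the same C7 radical tin-free at room temperature, where hydrogen transfer outruns ring opening, and rejoins the route at 22.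

**Further compounds**
F1 | step 10 | pyrrolidine amide of acid 15 | O=C(/C=C(\C)C[C@@H](O[Si](CC)(CC)CC)/C=C(\C)CC[C@@H](O[Si](C)(C)C(C)(C)C)[C@H](C)C(=O)OC)N1CCCC1
F2 | step 10 | cyclobutaniminium triflate (pyrrolidinium ylidene analogue of ketone 18) | [O-]S(=O)(=O)C(F)(F)F.C1CC[N+](C1)=C3[C@H]4C(=C)C[C@@H](O[Si](CC)(CC)CC)[C@@H]3[C@@]4(C)CC[C@@H](O[Si](C)(C)C(C)(C)C)[C@H](C)C(=O)OC
F3 | step 11 | trimethylsilyl ketene acetal of 18 (geometry not defined) | O=C1[C@H]2C(=C)C[C@@H](O[Si](CC)(CC)CC)[C@@H]1[C@@]2(C)CC[C@@H](O[Si](C)(C)C(C)(C)C)C(C)=C(OC)O[Si](C)(C)C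
F4 | step 11 | methyl (1S,2S,5R,6S,7S,8S,11R)-5-[(tert-butyldimethylsilyl)oxy]-7-hydroxy-2,6-dimethyl-9-methylidene-11-[(triethylsilyl)oxy]tricyclo[5.4.0.0(2,8)]undecane-6-carboxylate | COC(=O)[C@]1(C)[C@]2(O)[C@H]3C(=C)C[C@@H](O[Si](CC)(CC)CC)[C@@H]2[C@@]3(C)CC[C@H]1O[Si](C)(C)C(C)(C)C
F5 | step 12 | caesium oxalate half-ester of the C7 alcohol (from 21) | [Cs+].COC(=O)[C@]1(C)[C@]2(OC(=O)C([O-])=O)[C@H]3C(=C)C[C@@H](O[Si](CC)(CC)CC)[C@@H]2[C@@]3(C)CC[C@H]1O[Si](C)(C)C(C)(C)C
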